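**Plan** (locants are those of the bicyclo[3.3.1]nonane name of the target)

- Retrosynthesis, first cut: both side-chain alkenes are cut at their CH2–CH= bonds (C7 prenyl, C6 4-methylpent-3-enyl), back to a 7-methylidene-6-vinyl bicycle.
- Second cut: C1–C8 and C5–C6. Ring B (C1, C9, C5, C6, C7, C8) loses its three-carbon bridge C8–C7–C6 and ring A flattens to 2-methylpropanoylphloroglucinol.
- Enabling feature: C1 and C5 each sit between the C9 carbonyl and a trione carbonyl (C2, C4). They are the two free, doubly activated ring carbons of the acylphloroglucinol, and C8 and C6 are the two ends of a bis-allylic 1,3-electrophile.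
- Forward: acylation gives aromatic ring A; a C7 dienyl biscarbonate is made by borylcupration and cross-coupling; one palladium-catalysed operation attaches it through C8 and C6, closing ring B and dearomatising ring A; the side chains are finished last.
- Stereochemistry: C6 from ligand-controlled face selection at an η3-allyl terminus (C1 and C5 follow from the bridge); C7 from exo-face hydroboration of the methylidene group.

Key step: step 5

Assumption: the (R,R)-ligand is taken to give the (6R) enantiomer of 10 shown; the sense of induction cannot be assigned with certainty in advance, and the (S,S)-ligand is used if it proves to be the opposite.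

**Step 1**
Reactants: 1 benzene-1,3,5-triol (phloroglucinol); 2 2-methylpropanoyl chloride
Product: 3 2-methyl-1-(2,4,6-trihydroxyphenyl)propan-1-one
Conditions: AlCl3, PhNO2/CH2Cl2, 0 to 60 °C; aq. HCl work-up
Reagents that add atoms: none
Why: Friedel–Crafts C-acylation of the very electron-rich triol should stop after one acyl group, which deactivates the ring and is held by hydrogen bonds to the flanking hydroxyls; no stereocentre is formed.

**Step 2**
Reactants: 4 but-2-yn-1-ol
Product: 5 (2Z)-3-(4,4,5,5-tetramethyl-1,3,2-dioxaborolan-2-yl)but-2-en-1-ol
Conditions: CuCl (cat.), PCy3, NaOtBu (cat.), B2pin2, MeOH, toluene, rt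
Reagents that add atoms: bis(pinacolato)diboron, CC1(C)OB(OC1(C)C)B1OC(C)(C)C(C)(C)O1
Why: Copper-catalysed borylcupration–protonation (formal hydroboration) of a propargylic alcohol adds Cu–B syn with copper next to the oxygen-bearing carbon and boron at C3, and protonation with retention gives the (2Z)-alkene with methyl and CH2OH cis; no stereocentre is formed.

**Step 3**
Reactants: 5 (2Z)-3-(4,4,5,5-tetramethyl-1,3,2-dioxaborolan-2-yl)but-2-en-1-ol; 6 2-bromoprop-2-en-1-ol
Product: 7 (2E)-3-methyl-4-methylidenepent-2-ene-1,5-diol
Conditions: Pd(dppf)Cl2 (cat.), K3PO4, THF/H2O, 45 °C; kept in solution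
Reagents that add atoms: none
Why: Suzuki–Miyaura coupling of an alkenyl boronate with an alkenyl bromide proceeds with retention at both sp2 carbons, so the (2E) geometry (methylidene-bearing carbon trans to CH2OH) follows from 5; no stereocentre is formed.

**Step 4**
Reactants: 7 (2E)-3-methyl-4-methylidenepent-2-ene-1,5-diol
Product: 8 (2E)-3-methyl-4-methylidenepent-2-ene-1,5-diyl dimethyl biscarbonate
Conditions: ClCO2Me, pyridine, DMAP (cat.), CH2Cl2, 0 °C
Reagents that add atoms: methyl chloroformate, COC(Cl)=O
Why: Acylation of both primary allylic alcohols with a chloroformate installs carbonate leaving groups that release their own base (methoxide) on ionisation; no stereocentre is formed.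

**Step 5**
Reactants: 3 2-methyl-1-(2,4,6-trihydroxyphenyl)propan-1-one; 8 (2E)-3-methyl-4-methylidenepent-2-ene-1,5-diyl dimethyl biscarbonate
Product: 10 (1S,5S,6R)-6-ethenyl-4-hydroxy-6-methyl-7-methylidene-3-(2-methylpropanoyl)bicyclo[3.3.1]non-3-ene-2,9-dione (methyl equatorial on ring B on the C4 side, vinyl axial on the C9 side), via mono-C-allylated phenol carbonate 9 (not isolated)
Conditions: Pd2(dba)3·CHCl3 (cat.), (R,R)-DACH-phenyl ligand [(1R,2R)-N,N'-bis(2-diphenylphosphanylbenzoyl)cyclohexane-1,2-diamine], Et3N, THF, 0 °C (slow addition of 8 to excess 3), then 45 °C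
Reagents that add atoms: none
Why: Proposed new method: zerovalent palladium first ionises the 2-substituted allyl carbonate of 8 (the less substituted alkene), the phenolate of 3 is C-allylated at one of its two free ring carbons to give 9 (O-allylation is reversible under the catalyst), and ionisation of the remaining trisubstituted allyl carbonate gives an η3-allyl complex that is attacked at its methyl-bearing terminus by the other free ring carbon of the C-protonated (cyclohexadienone) tautomer of the phenolate, so that C1–C8 and C5–C6 form with CO2 and methanol as the only by-products. The closest known reaction types are the palladium-catalysed dearomative conjunctive allylic annulation of 3,5-dialkylated acylphloroglucinols with 2-methylidenepropane-1,3-diyl dicarbonates and asymmetric Tsuji–Trost ring closures of tethered phenols or enolates onto a methyl-substituted allyl terminus that give a methyl/vinyl quaternary carbon; not yet shown are ring carbons that keep their hydrogen and a dienyl bis-electrophile. Ring B (C1, C9, C5, C6, C7, C8) closes by 6-exo attack on the allyl unit, the eight-membered alternative at the CH2 terminus and closure through the acyl-bearing C3 (two adjacent quaternary carbons) being disfavoured. C6 is set by the ligand, which selects one face of the η3-allyl after fast π-σ-π exchange through its CH2 terminus; C1 and C5 follow because a three-atom bridge can only span the ring cis, and their sense relative to C6 (methyl equatorial, vinyl axial) is expected from the s-trans preference of the 2,3-disubstituted diene unit methylidene=C7–C6=CH, which keeps C8 syn to the allyl CH and anti to the methyl group as the ring closes. The step needs chemoselective ionisation (2-substituted before 3,3-disubstituted allyl carbonate, helped by slow addition of 8 to excess 3), C- over O-closure (the chroman from O-attack should re-ionise on warming) and attack at C6 and not at the methylidene carbon (which is not part of the η3 unit formed from the E-alkene).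

**Step 6**
Reactants: 10 (1S,5S,6R)-6-ethenyl-4-hydroxy-6-methyl-7-methylidene-3-(2-methylpropanoyl)bicyclo[3.3.1]non-3-ene-2,9-dione; 11 1-bromo-2-methylprop-1-ene
Product: 13 (1S,5S,6S,7R)-4-hydroxy-6-methyl-7-(3-methylbut-2-en-1-yl)-6-(4-methylpent-3-en-1-yl)-3-(2-methylpropanoyl)bicyclo[3.3.1]non-3-ene-2,9-dione, via tris(9-BBN) adduct 12 (not isolated)
Conditions: 9-BBN (3.3 equiv), THF, 0 to 40 °C; then 11, Pd(dppf)Cl2 (cat.), AsPh3, aq. K3PO4, DMF, 50 °C; citric acid work-up
Reagents that add atoms: 9-borabicyclo[3.3.1]nonane, [H]B1C2CCCC1CCC2 (its boron is carried in 12 only and is lost again before 13)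
Why: Anti-Markovnikov syn-hydroboration of both terminal alkenes with 9-BBN (the first equivalent is taken up by the enol O–H as a boron chelate that also masks the trione) followed by B-alkyl Suzuki–Miyaura coupling turns vinyl into 4-methylpent-3-enyl and methylidene into 3-methylbut-2-enyl without exposing a trisubstituted alkene to the borane, and C7 is set in the hydroboration, which should occur on the exo face of the methylidene group because its endo face lies against the enolised trione bridge of the chair–chair bicycle, leaving H exo and the new chain endo (7R).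

**Compound list**

1 | benzene-1,3,5-triol (phloroglucinol) | Oc1cc(O)cc(O)c1 | starting material
2 | 2-methylpropanoyl chloride | CC(C)C(Cl)=O | starting material
3 | 2-methyl-1-(2,4,6-trihydroxyphenyl)propan-1-one | CC(C)C(=O)c1c(O)cc(O)cc1O | intermediate
4 | but-2-yn-1-ol | CC#CCO | starting material
5 | (2Z)-3-(4,4,5,5-tetramethyl-1,3,2-dioxaborolan-2-yl)but-2-en-1-ol | OC/C=C(\C)B1OC(C)(C)C(C)(C)O1 | intermediate
6 | 2-bromoprop-2-en-1-ol | OCC(Br)=C | starting material
7 | (2E)-3-methyl-4-methylidenepent-2-ene-1,5-diol | OC/C=C(\C)C(=C)CO | intermediate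
8 | (2E)-3-methyl-4-methylidenepent-2-ene-1,5-diyl dimethyl biscarbonate | COC(=O)OC/C=C(\C)C(=C)COC(=O)OC | intermediate
9 | methyl (2E)-3-methyl-4-methylidene-5-[2,4,6-trihydroxy-3-(2-methylpropanoyl)phenyl]pent-2-en-1-yl carbonate | CC(C)C(=O)c1c(O)cc(O)c(CC(=C)/C(C)=C/COC(=O)OC)c1O | intermediate
10 | (1S,5S,6R)-6-ethenyl-4-hydroxy-6-methyl-7-methylidene-3-(2-methylpropanoyl)bicyclo[3.3.1]non-3-ene-2,9-dione | C=C[C@@]1(C)C(=C)C[C@@H]2C(=O)C(C(=O)C(C)C)=C(O)[C@H]1C2=O | intermediate
11 | 1-bromo-2-methylprop-1-ene | CC(C)=CBr | starting material
12 | tris(9-BBN) adduct of 10: 9-borabicyclo[3.3.1]nonan-9-yl groups on the enol oxygen, on the methyl carbon at C7 (endo, H at C7 exo) and on the terminal carbon of the C6 ethyl chain; C1, C5, C6 as in 10 | C(C[C@@]1(C)[C@H](CB3C4CCCC3CCC4)C[C@@H]2C(=O)C(C(=O)C(C)C)=C(OB5C6CCCC5CCC6)[C@H]1C2=O)B7C8CCCC7CCC8 | intermediate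
13 | (1S,5S,6S,7R)-4-hydroxy-6-methyl-7-(3-methylbut-2-en-1-yl)-6-(4-methylpent-3-en-1-yl)-3-(2-methylpropanoyl)bicyclo[3.3.1]non-3-ene-2,9-dione | CC(C)=CCC[C@@]1(C)[C@H](CC=C(C)C)C[C@@H]2C(=O)C(C(=O)C(C)C)=C(O)[C@H]1C2=O | target

**Step count:** 6 steps in total. Longest linear sequence: 5 steps (4 → 5 → 7 → 8 → 10 → 13).

**Steps most likely to fail**

Step 5. The ring closure may run through a phenol oxygen to a 2-methyl-2-vinylchroman that does not re-ionise, the C-protonated tautomer needed for bridging may react too slowly, a second intermolecular allylation may intervene, or the allyl face and the fold (methyl axial instead of equatorial) may be poorly controlled. The fallback uses known reaction types only, sets out from 3 and 7 and returns at 10. Pd(PPh3)4/Et3B-promoted direct C-allylation of 3 with the free diol 7 (C-selective for phloroglucinols, water as by-product) should give 1-{2,4,6-trihydroxy-3-[(3E)-5-hydroxy-3-methyl-2-methylidenepent-3-en-1-yl]phenyl}-2-methylpropan-1-one F1, which is isolated. A separate Pd(PPh3)4/Et3B cyclisation of F1 at high dilution should give the racemate of 10 F2, from which the isomer with the opposite fold is removed by chromatography. The acidic enolised trione is then resolved by crystallisation of its 1-phenylethanaminium salt F3 (from the amine enantiomer that furnishes the drawn configuration of 10), and dilute acid releases 10.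

Step 6. The dialkylborane may reduce the C9 ketone, the methylidene group may be attacked on the wrong face if ring B reacts through a boat, or the second coupling at the hindered C7 arm may stall. The fallback sets out from 10 and returns at 13. Hydroboration with pinacolborane catalysed by [Ir(cod)Cl]2/dppe, which leaves ketones untouched, should give the bis(pinacol boronate) F4. KHF2 converts it into the bis(potassium trifluoroborate) F5, and Suzuki–Miyaura coupling of F5 with 11 (PdCl2(dppf), Cs2CO3, toluene/H2O) gives 13.

Step 3. The boronate may protodeboronate under aqueous base, or the 2,3-disubstituted diene diol may dimerise or polymerise on concentration. The fallback sets out from 5 and returns at 7. Iododeboronation of 5 with N-iodosuccinimide (retention) should give (2E)-3-iodobut-2-en-1-ol F6. Stille coupling of F6 with 2-(tributylstannyl)prop-2-en-1-ol (Pd2(dba)3, AsPh3, CuI, DMF, rt, no aqueous base) gives 7, which is carried into step 4 as a solution.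

**Further compounds**

F1 | step 5 | 1-{2,4,6-trihydroxy-3-[(3E)-5-hydroxy-3-methyl-2-methylidenepent-3-en-1-yl]phenyl}-2-methylpropan-1-one | CC(C)C(=O)c1c(O)cc(O)c(CC(=C)/C(C)=C/CO)c1O
F2 | step 5 | racemate of 10 (both enantiomers, 1:1) | C=C[C@@]1(C)C(=C)C[C@@H]2C(=O)C(C(=O)C(C)C)=C(O)[C@H]1C2=O.C=C[C@]1(C)C(=C)C[C@H]2C(=O)C(C(=O)C(C)C)=C(O)[C@@H]1C2=O
F3 | step 5 | 1-phenylethanaminium enolate salt of 10 (cation drawn without its configuration) | C=C[C@@]1(C)C(=C)C[C@@H]2C(=O)C(C(=O)C(C)C)=C([O-])[C@H]1C2=O.CC([NH3+])c1ccccc1
F4 | step 6 | bis(pinacol boronate): 13 with each 2-methylprop-1-enyl group replaced by a 4,4,5,5-tetramethyl-1,3,2-dioxaborolan-2-yl group | CC1(C)OB(OC1(C)C)CC[C@@]2(C)[C@H](CB3OC(C)(C)C(C)(C)O3)C[C@@H]4C(=O)C(C(=O)C(C)C)=C(O)[C@H]2C4=O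
F5 | step 6 | bis(potassium trifluoroborate) derived from F4 | [K+].[K+].F[B-](F)(F)CC[C@@]1(C)[C@H](C[B-](F)(F)F)C[C@@H]2C(=O)C(C(=O)C(C)C)=C(O)[C@H]1C2=O
F6 | step 3 | (2E)-3-iodobut-2-en-1-ol | OC/C=C(\C)I
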